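**Retrosynthetic overview**
- The dihydropyran ring is closed last, onto a purchased six-membered carbocycle at the quinone oxidation level. The 6-hydroxychroman is a hydroquinone mono-ether: O1 (on C8a) is para to the C6 hydroxyl and C4a is the ring carbon next to C8a, so C4a–C8a map onto trimethyl-1,4-benzoquinone. Its only unsubstituted ring carbon (future C4a) takes a C4 radical, the adjacent carbonyl carbon (future C8a) takes the tertiary O1, and the other carbonyl ends as the C6 phenol.
- The C4 radical donor already carries O1 and C2: a five-membered cyclic boronic half-ester (1,2-oxaborolan-2-ol) of the (S)-tertiary alcohol, made from a 2-methyl-2-alkyloxetane by reductive C–O cleavage and borylation. The oxetane (C2 stereocentre) comes from a methyl ketone by catalytic asymmetric double methylene transfer.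
- The methyl ketone (C4′, C8′, isopropenyl tail) comes from (E)-geranylacetone: ketal, allylic oxidation of the terminal E-methyl, one double asymmetric hydrogenation, tosylate/Grignard coupling with an isopentenyl unit, ketal removal.

Key step: step 9

Assumption: (E)-geranylacetone is taken as the isomerically pure commercial material, and for the two enantioselective catalysts (steps 3 and 7) the ligand enantiomer named is the one assumed to give the configuration drawn; if a model run showed the opposite sense, the mirror-image ligand would be used with nothing else changed.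

**Step 1**
Reactants: 1 (5E)-6,10-dimethylundeca-5,9-dien-2-one ((E)-geranylacetone)
Product: 2 2-[(3E)-4,8-dimethylnona-3,7-dien-1-yl]-2-methyl-1,3-dioxolane
Conditions: ethylene glycol (3 equiv), PPTS (5 mol %), benzene, reflux, Dean–Stark
Reagents that add atoms: ethylene glycol, OCCO
Why: Acid-catalysed ketalisation with removal of water masks the ketone for the later Grignard step, and the weak pyridinium acid should leave the two trisubstituted alkenes in place.

**Step 2**
Reactants: 2 2-[(3E)-4,8-dimethylnona-3,7-dien-1-yl]-2-methyl-1,3-dioxolane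
Product: 3 (2E,6E)-2,6-dimethyl-9-(2-methyl-1,3-dioxolan-2-yl)nona-2,6-dien-1-ol
Conditions: SeO2 (0.3 equiv), t-BuOOH (70 % aq., 3 equiv), CH2Cl2, 0 °C to rt
Reagents that add atoms: tert-butyl hydroperoxide, CC(C)(C)OO
Why: Selenium dioxide allylic oxidation (ene reaction, then [2,3]-sigmatropic shift) is known to take the terminal gem-dimethyl alkene of geranyl-type chains at its E-methyl group, so the E-allylic alcohol should form with the internal alkene left alone.

**Step 3**
Reactants: 3 (2E,6E)-2,6-dimethyl-9-(2-methyl-1,3-dioxolan-2-yl)nona-2,6-dien-1-ol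
Product: 4 (2S,6R)-2,6-dimethyl-9-(2-methyl-1,3-dioxolan-2-yl)nonan-1-ol
Conditions: H2 (50 bar), [Ir(cod)(L)][B(C6H3(CF3)2)4] (1 mol %; L = (S)-8-(di-tert-butylphosphanyloxy)-2-phenyl-5,6,7,8-tetrahydroquinoline), CH2Cl2, rt
Reagents that add atoms: none
Why: Iridium-catalysed asymmetric hydrogenation of trisubstituted alkenes with a pyridine–phosphinite ligand; both E-alkenes have the same shape (H on the head-side carbon, methyl on the tail-side carbon), so one catalyst enantiomer should add H2 to the same face of each and set C6 (R) and C2 (S) by catalyst control.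

**Step 4**
Reactants: 4 (2S,6R)-2,6-dimethyl-9-(2-methyl-1,3-dioxolan-2-yl)nonan-1-ol
Product: 5 (2S,6R)-2,6-dimethyl-9-(2-methyl-1,3-dioxolan-2-yl)nonyl 4-methylbenzenesulfonate
Conditions: TsCl (1.3 equiv), Et3N (2 equiv), DMAP (5 mol %), CH2Cl2, 0 °C to rt
Reagents that add atoms: 4-methylbenzenesulfonyl chloride, Cc1ccc(cc1)S(Cl)(=O)=O
Why: Sulfonylation of the primary alcohol under basic conditions touches neither the ketal nor the stereocentres.

**Step 5**
Reactants: 5 (2S,6R)-2,6-dimethyl-9-(2-methyl-1,3-dioxolan-2-yl)nonyl 4-methylbenzenesulfonate; 6 4-bromo-2-methylbut-1-ene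
Product: 8 2-methyl-2-[(4R,8S)-4,8,12-trimethyltridec-12-en-1-yl]-1,3-dioxolane, via Grignard reagent 7 (not isolated)
Conditions: 6, Mg, THF, rt (gives 7, 2.5 equiv); then 5, Li2CuCl4 (5 mol %), THF, −78 °C to rt
Reagents that add atoms: none
Why: Copper-catalysed sp3–sp3 coupling of a primary tosylate with a Grignard reagent (Kochi–Schlosser type) is reliable for β-branched tosylates and installs the isopropenyl tail without touching the adjacent stereocentre, while the ketal shields the carbonyl.

**Step 6**
Reactants: 8 2-methyl-2-[(4R,8S)-4,8,12-trimethyltridec-12-en-1-yl]-1,3-dioxolane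
Product: 9 (6R,10S)-6,10,14-trimethylpentadec-14-en-2-one
Conditions: PPTS (0.2 equiv), acetone/H2O (10:1), 55 °C
Reagents that add atoms: water, O
Why: Mild acid-catalysed ketal hydrolysis frees the methyl ketone, and the weak acid should not hydrate or isomerise the 1,1-disubstituted alkene.

**Step 7**
Reactants: 9 (6R,10S)-6,10,14-trimethylpentadec-14-en-2-one
Product: 11 (2R)-2-methyl-2-[(4R,8S)-4,8,12-trimethyltridec-12-en-1-yl]oxetane, via epoxide 10 (not isolated)
Conditions: dimethylsulfoxonium methylide (THF solution, 1.2 then 2.0 equiv), LaLi3((R)-1,1′-binaphthalene-2,2′-diolate)3 (5 then 15 mol %), tris(2,4,6-trimethoxyphenyl)phosphine oxide (5 mol %), 5 Å MS, THF, rt then 45 °C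
Reagents that add atoms: dimethylsulfoxonium methylide, [CH2-][S+](C)(C)=O
Why: Catalytic asymmetric Corey–Chaykovsky epoxidation of a methyl ketone by the lanthanum–lithium binaphthoxide catalyst sets C2 (R) by catalyst control, and a second ylide then expands the epoxide at its CH2 carbon (4-exo-tet closure) without touching the quaternary carbon; this ring expansion should be faster for the major epoxide diastereomer and so raise the diastereomeric purity.

**Step 8**
Reactants: 11 (2R)-2-methyl-2-[(4R,8S)-4,8,12-trimethyltridec-12-en-1-yl]oxetane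
Product: 13 (5S)-5-methyl-5-[(4R,8S)-4,8,12-trimethyltridec-12-en-1-yl]-1,2-oxaborolan-2-ol, via dilithio alkoxide 12 (not isolated)
Conditions: Li (5 equiv), 4,4′-di-tert-butylbiphenyl (10 mol %), THF, 0 °C; B(OMe)3 (3 equiv), −78 °C to rt; 1 M HCl
Reagents that add atoms: trimethyl borate, COB(OC)OC; water, O
Why: Reductive lithiation of an oxetane by an arene radical anion cleaves the less substituted C–O bond to a primary γ-lithio alkoxide, which is borylated by the borate ester and closes to the cyclic boronic half-ester on acidic work-up; the tertiary C–O bond is not broken, so the configuration is kept (the descriptor becomes S only because boron ranks below carbon).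

**Step 9**
Reactants: 13 (5S)-5-methyl-5-[(4R,8S)-4,8,12-trimethyltridec-12-en-1-yl]-1,2-oxaborolan-2-ol; 14 2,3,5-trimethylcyclohexa-2,5-diene-1,4-dione
Product: 19 (2R)-2,5,7,8-tetramethyl-2-[(4R,8S)-4,8,12-trimethyltridec-12-en-1-yl]-3,4-dihydro-2H-chromen-6-ol, via catechol boronate 15 (not isolated), via alkylhydroquinone 16 (not isolated), via hydroxyalkylquinone 17 (not isolated), via cyclic hemiketal 18 (not isolated)
Conditions: catechol (1.1 equiv), 14 (2.5 equiv), di-tert-butyl hyponitrite (5 mol %), camphor-10-sulfonic acid (20 mol %), 4 Å MS, CH2Cl2, Ar, rt then 40 °C; aq. NaHCO3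
Reagents that add atoms: none
Why: Proposed new method: catechol converts 13 in the flask into the B-alkyl catechol boronate 15, whose primary C4 radical (released first by the hyponitrite-derived tert-butoxyl radical and then, in a chain, by homolytic substitution at boron by the adduct oxyl radical) adds to the only unsubstituted ring carbon of 14 and gives, after tautomerisation, hydroquinone 16 with the C4–C4a bond; the excess of 14 re-oxidises 16 to quinone 17 and is itself reduced to trimethylhydroquinone. Under sulfonic acid catalysis the tertiary hydroxyl of 17 attacks the neighbouring ring carbonyl (6-exo-trig, cyclic hemiketal 18, O1–C8a bond), 18 loses water to an aromatic-stabilised oxocarbenium ion, and trimethylhydroquinone reduces this ion to the phenol, which closes the dihydropyran ring for good and returns 14, so the whole step is redox-neutral. The closest known reactions are the radical conjugate alkylation of quinones by trialkylboranes and B-alkyl catecholboranes (C–C bond) and the quinone-mediated acid etherification of hydroquinones, including the configuration-retaining ring closure of tocopherylquinone-type γ-hydroxyalkyl quinones through their hemiketals (C–O bond). No new stereocentre is formed, and C2 keeps its configuration because the C2–O bond is never broken: the tertiary oxygen is the nucleophile and the quinone oxygen is the one lost as water. The step needs C- over O-attack at a single ring position (secured by the primary radical and the three methyl groups of 14), closure at the carbonyl next to the new chain (the only one a six-membered ring can reach), and survival of the isopropenyl group and tertiary alcohol (weak acid load in CH2Cl2, no strong oxidant).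

**Compound list**
1 | (5E)-6,10-dimethylundeca-5,9-dien-2-one | CC(=O)CC/C=C(\C)CCC=C(C)C | starting material
2 | 2-[(3E)-4,8-dimethylnona-3,7-dien-1-yl]-2-methyl-1,3-dioxolane | CC1(CC/C=C(\C)CCC=C(C)C)OCCO1 | intermediate
3 | (2E,6E)-2,6-dimethyl-9-(2-methyl-1,3-dioxolan-2-yl)nona-2,6-dien-1-ol | CC1(CC/C=C(\C)CC/C=C(\C)CO)OCCO1 | intermediate
4 | (2S,6R)-2,6-dimethyl-9-(2-methyl-1,3-dioxolan-2-yl)nonan-1-ol | OC[C@@H](C)CCC[C@@H](C)CCCC1(C)OCCO1 | intermediate
5 | (2S,6R)-2,6-dimethyl-9-(2-methyl-1,3-dioxolan-2-yl)nonyl 4-methylbenzenesulfonate | Cc1ccc(cc1)S(=O)(=O)OC[C@@H](C)CCC[C@@H](C)CCCC1(C)OCCO1 | intermediate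
6 | 4-bromo-2-methylbut-1-ene | C=C(C)CCBr | starting material
7 | (3-methylbut-3-en-1-yl)magnesium bromide | C=C(C)CC[Mg]Br | intermediate
8 | 2-methyl-2-[(4R,8S)-4,8,12-trimethyltridec-12-en-1-yl]-1,3-dioxolane | C=C(C)CCC[C@@H](C)CCC[C@@H](C)CCCC1(C)OCCO1 | intermediate
9 | (6R,10S)-6,10,14-trimethylpentadec-14-en-2-one | C=C(C)CCC[C@@H](C)CCC[C@@H](C)CCCC(C)=O | intermediate
10 | (2R)-2-methyl-2-[(4R,8S)-4,8,12-trimethyltridec-12-en-1-yl]oxirane | C=C(C)CCC[C@@H](C)CCC[C@@H](C)CCC[C@]1(C)CO1 | intermediate
11 | (2R)-2-methyl-2-[(4R,8S)-4,8,12-trimethyltridec-12-en-1-yl]oxetane | C=C(C)CCC[C@@H](C)CCC[C@@H](C)CCC[C@]1(C)CCO1 | intermediate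
12 | lithium (3S,7R,11S)-1-lithio-3,7,11,15-tetramethylhexadec-15-en-3-olate | C=C(C)CCC[C@@H](C)CCC[C@@H](C)CCC[C@](O[Li])(C)CC[Li] | intermediate
13 | (5S)-5-methyl-5-[(4R,8S)-4,8,12-trimethyltridec-12-en-1-yl]-1,2-oxaborolan-2-ol | C=C(C)CCC[C@@H](C)CCC[C@@H](C)CCC[C@]1(C)CCB(O)O1 | intermediate
14 | 2,3,5-trimethylcyclohexa-2,5-diene-1,4-dione | CC1=CC(=O)C(C)=C(C)C1=O | starting material
15 | (3S,7R,11S)-1-(1,3,2-benzodioxaborol-2-yl)-3,7,11,15-tetramethylhexadec-15-en-3-ol | C=C(C)CCC[C@@H](C)CCC[C@@H](C)CCC[C@](O)(C)CCB1Oc2ccccc2O1 | intermediate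
16 | 2-[(3R,7R,11S)-3-hydroxy-3,7,11,15-tetramethylhexadec-15-en-1-yl]-3,5,6-trimethylbenzene-1,4-diol | C=C(C)CCC[C@@H](C)CCC[C@@H](C)CCC[C@](O)(C)CCc1c(C)c(O)c(C)c(C)c1O | intermediate
17 | 2-[(3R,7R,11S)-3-hydroxy-3,7,11,15-tetramethylhexadec-15-en-1-yl]-3,5,6-trimethylcyclohexa-2,5-diene-1,4-dione | C=C(C)CCC[C@@H](C)CCC[C@@H](C)CCC[C@](O)(C)CCC1=C(C)C(=O)C(C)=C(C)C1=O | intermediate
18 | (2R)-8a-hydroxy-2,5,7,8-tetramethyl-2-[(4R,8S)-4,8,12-trimethyltridec-12-en-1-yl]-3,4-dihydro-2H-chromen-6(8aH)-one (both C8a epimers) | C=C(C)CCC[C@@H](C)CCC[C@@H](C)CCC[C@]1(C)CCC2=C(C)C(=O)C(C)=C(C)C2(O)O1 | intermediate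
19 | (2R)-2,5,7,8-tetramethyl-2-[(4R,8S)-4,8,12-trimethyltridec-12-en-1-yl]-3,4-dihydro-2H-chromen-6-ol | C=C(C)CCC[C@@H](C)CCC[C@@H](C)CCC[C@]1(C)CCc2c(C)c(O)c(C)c(C)c2O1 | target

Total step count: 9. Longest linear sequence: 9 steps (from 1).

**Steps most likely to fail**

Step 9. The radical chain may stall (slow substitution at boron by the hindered oxyl radical), the radical may attack a quinone oxygen, or the acid may ionise the tertiary C–O bond (loss of configuration) or isomerise the terminal alkene. The fallback sets out from 13 and 14 and comes back at 19, making the two bonds one after the other by known chemistry. AgNO3 (0.2 equiv) and K2S2O8 (3 equiv) in CH2Cl2/H2O at rt (persulfate-driven radical alkylation of quinones by boronic acids) should give quinone 17, which is isolated. Ascorbic acid (5 equiv) with camphor-10-sulfonic acid (0.2 equiv) in MeCN/H2O at 40 °C should then close it through hemiketal 18 to 19 (reduction of the cyclic hemiketal of a γ-hydroxyalkyl quinone). It makes no compound beyond the list: none F0.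

Step 8. Electron transfer may cleave the tertiary instead of the primary C–O bond, or the γ-oxido alkyllithium may decompose before it is borylated. The fallback sets out from 11 and comes back at 17, forming the C4–C4a bond by a polar route without boron. Commercial 1,4-dimethoxy-2,3,5-trimethylbenzene is lithiated at its one ring position (n-BuLi, TMEDA, THF) to (2,5-dimethoxy-3,4,6-trimethylphenyl)lithium F1. With BF3·OEt2 at −78 °C, F1 should open 11 at the CH2–O carbon (SN2, quaternary carbon untouched) to (3R,7R,11S)-1-(2,5-dimethoxy-3,4,6-trimethylphenyl)-3,7,11,15-tetramethylhexadec-15-en-3-ol F2. Oxidative demethylation with (NH4)2Ce(NO3)6 in MeCN/H2O at 0 °C should give quinone 17, which is closed to 19 with ascorbic acid and camphor-10-sulfonic acid as in the fallback for step 9.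

Step 7. The catalyst may discriminate poorly between the faces of a ketone whose two substituents (methyl and a long n-alkyl chain) differ little near the carbonyl, or the ring expansion may stop at the epoxide. The fallback sets out from 9 and comes back at 11, setting C2 by a Sharpless asymmetric epoxidation instead.
- Horner–Wadsworth–Emmons olefination (triethyl phosphonoacetate, NaH, THF) gives, after separation from the Z isomer, ethyl (2E,7R,11S)-3,7,11,15-tetramethylhexadeca-2,15-dienoate F3.
- i-Bu2AlH (CH2Cl2, −78 °C) gives (2E,7R,11S)-3,7,11,15-tetramethylhexadeca-2,15-dien-1-ol F4.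
- Ti(OiPr)4, D-(−)-diethyl tartrate, t-BuOOH, 4 Å MS, CH2Cl2, −20 °C gives [(2R,3R)-3-methyl-3-[(4R,8S)-4,8,12-trimethyltridec-12-en-1-yl]oxiran-2-yl]methanol F5.
- NaAlH2(OCH2CH2OMe)2 in THF at 0 °C (hydride to C2) gives (3R,7R,11S)-3,7,11,15-tetramethylhexadec-15-ene-1,3-diol F6.
- TsCl/pyridine at 0 °C gives the primary tosylate (3R,7R,11S)-3-hydroxy-3,7,11,15-tetramethylhexadec-15-en-1-yl 4-methylbenzenesulfonate F7.
- KOtBu in THF closes F7 to oxetane 11 (Williamson, 4-exo-tet, C2–O bond untouched).

**Further compounds**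
F0 | step 9 | none | none
F1 | step 8 | (2,5-dimethoxy-3,4,6-trimethylphenyl)lithium | [Li]c1c(C)c(OC)c(C)c(C)c1OC
F2 | step 8 | (3R,7R,11S)-1-(2,5-dimethoxy-3,4,6-trimethylphenyl)-3,7,11,15-tetramethylhexadec-15-en-3-ol | C=C(C)CCC[C@@H](C)CCC[C@@H](C)CCC[C@](O)(C)CCc1c(C)c(OC)c(C)c(C)c1OC
F3 | step 7 | ethyl (2E,7R,11S)-3,7,11,15-tetramethylhexadeca-2,15-dienoate | C=C(C)CCC[C@@H](C)CCC[C@@H](C)CCC/C(C)=C/C(=O)OCC
F4 | step 7 | (2E,7R,11S)-3,7,11,15-tetramethylhexadeca-2,15-dien-1-ol | C=C(C)CCC[C@@H](C)CCC[C@@H](C)CCC/C(C)=C/CO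
F5 | step 7 | [(2R,3R)-3-methyl-3-[(4R,8S)-4,8,12-trimethyltridec-12-en-1-yl]oxiran-2-yl]methanol | C=C(C)CCC[C@@H](C)CCC[C@@H](C)CCC[C@]1(C)[C@@H](CO)O1
F6 | step 7 | (3R,7R,11S)-3,7,11,15-tetramethylhexadec-15-ene-1,3-diol | C=C(C)CCC[C@@H](C)CCC[C@@H](C)CCC[C@](O)(C)CCO
F7 | step 7 | (3R,7R,11S)-3-hydroxy-3,7,11,15-tetramethylhexadec-15-en-1-yl 4-methylbenzenesulfonate | C=C(C)CCC[C@@H](C)CCC[C@@H](C)CCC[C@](O)(C)CCOS(=O)(=O)c1ccc(C)cc1
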